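**Strategy.** Ring B is disconnected at C7–C8 (labdane numbering). C8, which carries the tertiary hydroxyl and the formyl carbon C17, is treated as a latent ketone flanked by C7H2. A ring A iodo ester is built by an enantioselective Ireland–Claisen rearrangement (C9, C10) and an epoxide–allylsilane cyclisation (C3, C5). It closes ring B by anionic acylation of a C7 carbanion onto the C8 ester. In the same flask a formyl anion equivalent adds to the new ketone anti to the axial C10 methyl, fixing the axial C8 hydroxyl and the equatorial C17. The key step thus gives ring B, the C7–C8 bond and the C8 stereocentre in one operation from a monocyclic precursor.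

Key step: step 10

Remark: atom labels C1–C20 follow labdane numbering of the target (C17 = formyl carbon, C20 = C10 methyl); the facial sense of the (4S,5S)-diazaborolidine controller in step 3 is assigned by analogy, and its (4R,5R) antipode would be used if the opposite sense applied.

Step 1
Reactants: 1 hex-5-ynoic acid
Product: 3 6-(trimethylsilyl)hex-5-ynoic acid, via trimethylsilyl ester 2 (not isolated)
Conditions: n-BuLi (2.1 equiv), THF, −78 °C; Me3SiCl (2.5 equiv), −78 °C → rt; 1 M HCl
Reagents that add atoms: chlorotrimethylsilane, C[Si](C)(C)Cl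
Why: Double deprotonation gives the carboxylate–acetylide dianion, C-silylation of the acetylide protects the alkyne terminus for the metathesis and hydroboration steps, and the O-silyl ester 2 should hydrolyse on acidic work-up (acetylide silylation).

Step 2
Reactants: 3 6-(trimethylsilyl)hex-5-ynoic acid; 4 geraniol
Product: 5 (2E)-3,7-dimethylocta-2,6-dien-1-yl 6-(trimethylsilyl)hex-5-ynoate
Conditions: DCC, DMAP (10 mol %), CH2Cl2, 0 °C → rt
Reagents that add atoms: none
Why: Steglich esterification of a primary allylic alcohol with an unhindered acid should proceed without allylic transposition or loss of the E geometry.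

Step 3
Reactants: 5 (2E)-3,7-dimethylocta-2,6-dien-1-yl 6-(trimethylsilyl)hex-5-ynoate
Product: 8 (2S,3R)-3-ethenyl-3,7-dimethyl-2-[4-(trimethylsilyl)but-3-yn-1-yl]oct-6-enoic acid, via boron enolate 6 (not isolated), via boryl carboxylate 7 (not isolated)
Conditions: (4S,5S)-2-bromo-4,5-diphenyl-1,3-bis(4-methylphenylsulfonyl)-1,3,2-diazaborolidine (1.2 equiv), i-Pr2NEt, CH2Cl2, −78 °C → rt; aqueous work-up
Reagents that add atoms: none
Why: Enantioselective Ireland–Claisen rearrangement of a chiral boron enolate, in which soft enolisation should give enolate 6 with the side chain cis to the O–B oxygen and its chair [3,3] transition state (C20 methyl axial because it is cis to the carbinol carbon of geraniol, side chain equatorial) sets the C9/C10 relative configuration while the C2-symmetric controller selects the face and hence the absolute configuration.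

Step 4
Reactants: 8 (2S,3R)-3-ethenyl-3,7-dimethyl-2-[4-(trimethylsilyl)but-3-yn-1-yl]oct-6-enoic acid
Product: 9 methyl (2S,3R)-3-ethenyl-3,7-dimethyl-2-[4-(trimethylsilyl)but-3-yn-1-yl]oct-6-enoate
Conditions: MeI, K2CO3, DMF, rt
Reagents that add atoms: iodomethane, CI
Why: O-Alkylation of the carboxylate (SN2 on iodomethane) esterifies the hindered acid without touching the C9 stereocentre.

Step 5
Reactants: 9 methyl (2S,3R)-3-ethenyl-3,7-dimethyl-2-[4-(trimethylsilyl)but-3-yn-1-yl]oct-6-enoate
Product: 10 methyl (2S,3R)-3-{2-[(2R)-3,3-dimethyloxiran-2-yl]ethyl}-3-methyl-2-[4-(trimethylsilyl)but-3-yn-1-yl]pent-4-enoate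
Conditions: 1,2:4,5-di-O-isopropylidene-β-D-erythro-2,3-hexodiulo-2,6-pyranose (D-fructose-derived ketone, 30 mol %), Oxone (2KHSO5·KHSO4·K2SO4), K2CO3, Bu4NHSO4, MeCN–(MeO)2CH2–aqueous borate buffer, 0 °C
Reagents that add atoms: potassium peroxymonosulfate (KHSO5, active component of Oxone), [K+].[O-]S(=O)(=O)OO
Why: Shi epoxidation, in which the chiral dioxirane should oxidise the electron-rich trisubstituted C3=C4 alkene much faster than the hindered vinyl group or the silylalkyne and the spiro transition state of the D-fructose-derived ketone delivers the (R)-epoxide at C3.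

Step 6
Reactants: 10 methyl (2S,3R)-3-{2-[(2R)-3,3-dimethyloxiran-2-yl]ethyl}-3-methyl-2-[4-(trimethylsilyl)but-3-yn-1-yl]pent-4-enoate
Product: 11 methyl (2S,3R,4E)-3-{2-[(2R)-3,3-dimethyloxiran-2-yl]ethyl}-3-methyl-6-(trimethylsilyl)-2-[4-(trimethylsilyl)but-3-yn-1-yl]hex-4-enoate
Conditions: allyltrimethylsilane (8 equiv), second-generation Hoveyda–Grubbs catalyst [RuCl2(H2IMes)(=CH-C6H4-2-O-i-Pr)] (10 mol %), CH2Cl2, 40 °C
Reagents that add atoms: allyltrimethylsilane, C=CC[Si](C)(C)C
Why: Olefin cross-metathesis, in which the vinyl group on the quaternary carbon cannot homodimerise and should couple with excess allyltrimethylsilane with loss of ethene to give mainly the (E)-allylsilane, either geometry being productive in step 7.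

Step 7
Reactants: 11 methyl (2S,3R,4E)-3-{2-[(2R)-3,3-dimethyloxiran-2-yl]ethyl}-3-methyl-6-(trimethylsilyl)-2-[4-(trimethylsilyl)but-3-yn-1-yl]hex-4-enoate
Product: 12 methyl (2S)-2-[(1R,2S,4R)-2-ethenyl-4-hydroxy-1,3,3-trimethylcyclohexyl]-6-(trimethylsilyl)hex-5-ynoate
Conditions: BF3·OEt2 (2 equiv), CH2Cl2, −78 °C; aqueous NaHCO3
Reagents that add atoms: none
Why: Lewis acid epoxide–allylsilane cyclisation (intramolecular Hosomi–Sakurai-type SE2' attack), in which C5 opens the epoxide at tertiary C4 with inversion through a chair transition state that has C3–O equatorial, the C10 methyl axial and in the plane of the allylsilane double bond (least allylic 1,3-strain) and the bulky C9 branch equatorial, so that C5 should be set with the new vinyl group equatorial and trans to the C9 branch while C3 keeps the epoxide configuration.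

Step 8
Reactants: 12 methyl (2S)-2-[(1R,2S,4R)-2-ethenyl-4-hydroxy-1,3,3-trimethylcyclohexyl]-6-(trimethylsilyl)hex-5-ynoate
Product: 14 methyl (2S)-2-[(1R,2S,4R)-4-hydroxy-2-(2-hydroxyethyl)-1,3,3-trimethylcyclohexyl]-6-(trimethylsilyl)hex-5-ynoate, via B-alkyl-9-BBN adduct 13 (not isolated)
Conditions: 9-borabicyclo[3.3.1]nonane (9-BBN, 3 equiv), THF, 0 °C → rt; then H2O2, pH 7 phosphate buffer, 0 °C
Reagents that add atoms: hydrogen peroxide, OO
Why: Anti-Markovnikov hydroboration of the terminal vinyl group with the bulky 9-BBN and oxidation with retention should give the primary C7 alcohol, since the ester and the silylalkyne react far more slowly and the neutral peroxide work-up keeps the C–Si bond.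

Step 9
Reactants: 14 methyl (2S)-2-[(1R,2S,4R)-4-hydroxy-2-(2-hydroxyethyl)-1,3,3-trimethylcyclohexyl]-6-(trimethylsilyl)hex-5-ynoate
Product: 15 methyl (2S)-2-[(1R,2S,4R)-4-hydroxy-2-(2-iodoethyl)-1,3,3-trimethylcyclohexyl]-6-(trimethylsilyl)hex-5-ynoate
Conditions: I2, PPh3, imidazole, CH2Cl2, 0 °C
Reagents that add atoms: iodine, II
Why: Appel-type iodination converts the primary alcohol by SN2 while the hindered secondary 3-OH next to the gem-dimethyl carbon should stay untouched.

Step 10
Reactants: 15 methyl (2S)-2-[(1R,2S,4R)-4-hydroxy-2-(2-iodoethyl)-1,3,3-trimethylcyclohexyl]-6-(trimethylsilyl)hex-5-ynoate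
Product: 18 (1S,2R,4aS,6R,8aR)-2-(1,3-dithian-2-yl)-5,5,8a-trimethyl-1-[4-(trimethylsilyl)but-3-yn-1-yl]decahydronaphthalene-2,6-diol, via alkyllithium 16 (not isolated), via ketone 17 (not isolated)
Conditions: t-BuLi (3.1 equiv), Et2O–pentane, −78 °C; then 2-lithio-1,3-dithiane (3 equiv, from 1,3-dithiane and n-BuLi, THF, −30 °C), −78 → −20 °C; aqueous NH4Cl
Reagents that add atoms: 1,3-dithiane, C1CSCSC1 (used as its 2-lithio derivative, [Li]C1SCCCS1)
Why: After deprotonation of the 3-OH, iodine–lithium exchange at C7 with t-BuLi gives alkyllithium 16, whose carbanion adds to the C8 ester carbonyl and expels methoxide, forming the C7–C8 bond and ketone 17. The closest known reaction type is the Parham-type anionic cyclisation of halo esters, an intramolecular acylation of an organolithium, and ring B closes in the 6-exo-trig mode. The ring fusion (C5, C10) and C9 are inherited from 15, and C9, now α to the ketone, already carries its side chain in the thermodynamically preferred equatorial position, so the trans-decalone should form. 2-Lithio-1,3-dithiane, a formyl anion equivalent, then adds to C8 in the same flask along the equatorial trajectory because the axial one is blocked by the syn-axial C10 methyl, which sets C8 with the hydroxyl axial (cis to C20) and C17 equatorial. The step needs the exchange to outrun attack of t-BuLi on the ester, which the very fast iodine–lithium exchange at −78 °C and the α-branched ester next to a quaternary carbon secure, and it needs cyclisation to outrun proton transfer, which the strain-free six-membered transition state favours. It also needs addition to 17 to outrun enolisation, which the low temperature and the excess of the sulfur-stabilised nucleophile should favour.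

Step 11
Reactants: 18 (1S,2R,4aS,6R,8aR)-2-(1,3-dithian-2-yl)-5,5,8a-trimethyl-1-[4-(trimethylsilyl)but-3-yn-1-yl]decahydronaphthalene-2,6-diol
Product: 20 methyl 5-[(1S,2R,4aS,6R,8aR)-2-(1,3-dithian-2-yl)-2,6-dihydroxy-5,5,8a-trimethyldecahydronaphthalen-1-yl]pent-2-ynoate, via alkynoic acid 19 (not isolated)
Conditions: CsF, CO2 (1 atm), DMSO, rt; AcOH; then Me3SiCHN2, MeOH–toluene, 0 °C
Reagents that add atoms: carbon dioxide, O=C=O; (trimethylsilyl)diazomethane, C[Si](C)(C)C=[N+]=[N-]
Why: Fluoride-promoted desilylative carboxylation, in which CsF cleaves the C(sp)–Si bond and the alkynyl anion equivalent is trapped by CO2, should give alkynoic acid 19, which the diazo reagent esterifies without touching the alcohols or the dithiane.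

Step 12
Reactants: 20 methyl 5-[(1S,2R,4aS,6R,8aR)-2-(1,3-dithian-2-yl)-2,6-dihydroxy-5,5,8a-trimethyldecahydronaphthalen-1-yl]pent-2-ynoate
Product: 22 methyl (2Z)-5-[(1S,2R,4aS,6R,8aR)-2-(1,3-dithian-2-yl)-2,6-dihydroxy-5,5,8a-trimethyldecahydronaphthalen-1-yl]-3-methylpent-2-enoate, via alkenylcopper adduct 21 (not isolated)
Conditions: Me2CuLi (5 equiv, from MeLi and CuI), THF, −78 °C; MeOH then aqueous NH4Cl at −78 °C
Reagents that add atoms: lithium dimethylcuprate, [Li+].C[Cu-]C
Why: Conjugate addition of the cuprate to the ynoate is a syn-carbocupration, and protonation of alkenylcopper adduct 21 at −78 °C with retention should place the new methyl trans to the ester and the chain cis to it (2Z), the lithium alkoxides of the two hydroxyls being inert.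

Step 13
Reactants: 22 methyl (2Z)-5-[(1S,2R,4aS,6R,8aR)-2-(1,3-dithian-2-yl)-2,6-dihydroxy-5,5,8a-trimethyldecahydronaphthalen-1-yl]-3-methylpent-2-enoate
Product: 23 (2Z)-5-[(1S,2R,4aS,6R,8aR)-2-(1,3-dithian-2-yl)-2,6-dihydroxy-5,5,8a-trimethyldecahydronaphthalen-1-yl]-3-methylpent-2-enoic acid
Conditions: LiOH, THF–MeOH–H2O, rt; then 1 M HCl to pH 3
Reagents that add atoms: lithium hydroxide, [Li+].[OH-]
Why: Saponification of the methyl ester should leave the β,β-disubstituted (Z)-enoate geometry and the base-stable dithiane unchanged.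

Step 14
Reactants: 23 (2Z)-5-[(1S,2R,4aS,6R,8aR)-2-(1,3-dithian-2-yl)-2,6-dihydroxy-5,5,8a-trimethyldecahydronaphthalen-1-yl]-3-methylpent-2-enoic acid
Product: 24 (2Z)-5-[(1S,2R,4aS,6R,8aR)-2-formyl-2,6-dihydroxy-5,5,8a-trimethyldecahydronaphthalen-1-yl]-3-methylpent-2-enoic acid
Conditions: PhI(OCOCF3)2 (1.5 equiv), NaHCO3, MeCN–H2O (9:1), 0 °C
Reagents that add atoms: water, O
Why: Oxidative dithioacetal hydrolysis with the hypervalent iodine reagent under buffered conditions unmasks C17 as the aldehyde in the last step, so that the sensitive α-hydroxy aldehyde meets no later reagent and no stereocentre is touched.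

**Compound list**

1 | hex-5-ynoic acid | C#CCCCC(=O)O | starting material
2 | trimethylsilyl 6-(trimethylsilyl)hex-5-ynoate (not isolated) | C[Si](C)(C)C#CCCCC(=O)O[Si](C)(C)C | intermediate
3 | 6-(trimethylsilyl)hex-5-ynoic acid | C[Si](C)(C)C#CCCCC(=O)O | intermediate
4 | geraniol, (2E)-3,7-dimethylocta-2,6-dien-1-ol | CC(C)=CCC/C(C)=C/CO | starting material
5 | (2E)-3,7-dimethylocta-2,6-dien-1-yl 6-(trimethylsilyl)hex-5-ynoate | CC(C)=CCC/C(C)=C/COC(=O)CCCC#C[Si](C)(C)C | intermediate
6 | boron enolate of 5 carrying the (4S,5S)-4,5-diphenyl-1,3-ditosyl-1,3,2-diazaborolidin-2-yl group on oxygen, side chain cis to O–B (not isolated) | CC(C)=CCC/C(C)=C/CO/C(OB1N(S(=O)(=O)c2ccc(C)cc2)[C@@H](c2ccccc2)[C@H](c2ccccc2)N1S(=O)(=O)c1ccc(C)cc1)=C/CCC#C[Si](C)(C)C | intermediate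
7 | O-[(4S,5S)-4,5-diphenyl-1,3-ditosyl-1,3,2-diazaborolidin-2-yl] carboxylate of acid 8 (not isolated) | C[Si](C)(C)C#CCC[C@H](C(=O)OB1N(S(=O)(=O)c2ccc(C)cc2)[C@@H](c2ccccc2)[C@H](c2ccccc2)N1S(=O)(=O)c1ccc(C)cc1)[C@](C=C)(C)CCC=C(C)C | intermediate
8 | (2S,3R)-3-ethenyl-3,7-dimethyl-2-[4-(trimethylsilyl)but-3-yn-1-yl]oct-6-enoic acid | C[Si](C)(C)C#CCC[C@H](C(=O)O)[C@](C=C)(C)CCC=C(C)C | intermediate
9 | methyl (2S,3R)-3-ethenyl-3,7-dimethyl-2-[4-(trimethylsilyl)but-3-yn-1-yl]oct-6-enoate | C[Si](C)(C)C#CCC[C@H](C(=O)OC)[C@](C=C)(C)CCC=C(C)C | intermediate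
10 | methyl (2S,3R)-3-{2-[(2R)-3,3-dimethyloxiran-2-yl]ethyl}-3-methyl-2-[4-(trimethylsilyl)but-3-yn-1-yl]pent-4-enoate | C[Si](C)(C)C#CCC[C@H](C(=O)OC)[C@](C=C)(C)CC[C@H]1OC1(C)C | intermediate
11 | methyl (2S,3R,4E)-3-{2-[(2R)-3,3-dimethyloxiran-2-yl]ethyl}-3-methyl-6-(trimethylsilyl)-2-[4-(trimethylsilyl)but-3-yn-1-yl]hex-4-enoate | C[Si](C)(C)C#CCC[C@H](C(=O)OC)[C@](/C=C/C[Si](C)(C)C)(C)CC[C@H]1OC1(C)C | intermediate
12 | methyl (2S)-2-[(1R,2S,4R)-2-ethenyl-4-hydroxy-1,3,3-trimethylcyclohexyl]-6-(trimethylsilyl)hex-5-ynoate | C[Si](C)(C)C#CCC[C@H](C(=O)OC)[C@]1(C)CC[C@@H](O)C(C)(C)[C@H]1C=C | intermediate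
13 | B-alkyl-9-BBN adduct of 12, boron on C7, drawn with the 3-OH free (not isolated) | C[Si](C)(C)C#CCC[C@H](C(=O)OC)[C@]1(C)CC[C@@H](O)C(C)(C)[C@H]1CCB1C2CCCC1CCC2 | intermediate
14 | methyl (2S)-2-[(1R,2S,4R)-4-hydroxy-2-(2-hydroxyethyl)-1,3,3-trimethylcyclohexyl]-6-(trimethylsilyl)hex-5-ynoate | C[Si](C)(C)C#CCC[C@H](C(=O)OC)[C@]1(C)CC[C@@H](O)C(C)(C)[C@H]1CCO | intermediate
15 | methyl (2S)-2-[(1R,2S,4R)-4-hydroxy-2-(2-iodoethyl)-1,3,3-trimethylcyclohexyl]-6-(trimethylsilyl)hex-5-ynoate | C[Si](C)(C)C#CCC[C@H](C(=O)OC)[C@]1(C)CC[C@@H](O)C(C)(C)[C@H]1CCI | intermediate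
16 | C7-lithio, O3-lithio derivative of 15 (not isolated) | C[Si](C)(C)C#CCC[C@H](C(=O)OC)[C@]1(C)CC[C@@H](O[Li])C(C)(C)[C@H]1CC[Li] | intermediate
17 | (1S,4aS,6R,8aR)-6-hydroxy-5,5,8a-trimethyl-1-[4-(trimethylsilyl)but-3-yn-1-yl]octahydronaphthalen-2(1H)-one (not isolated) | C[Si](C)(C)C#CCC[C@H]1[C@]2(C)CC[C@@H](O)C(C)(C)[C@H]2CCC1=O | intermediate
18 | (1S,2R,4aS,6R,8aR)-2-(1,3-dithian-2-yl)-5,5,8a-trimethyl-1-[4-(trimethylsilyl)but-3-yn-1-yl]decahydronaphthalene-2,6-diol | C[Si](C)(C)C#CCC[C@H]1[C@]2(C)CC[C@@H](O)C(C)(C)[C@H]2CC[C@]1(O)C1SCCCS1 | intermediate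
19 | 5-[(1S,2R,4aS,6R,8aR)-2-(1,3-dithian-2-yl)-2,6-dihydroxy-5,5,8a-trimethyldecahydronaphthalen-1-yl]pent-2-ynoic acid (not isolated) | OC(=O)C#CCC[C@H]1[C@]2(C)CC[C@@H](O)C(C)(C)[C@H]2CC[C@]1(O)C1SCCCS1 | intermediate
20 | methyl 5-[(1S,2R,4aS,6R,8aR)-2-(1,3-dithian-2-yl)-2,6-dihydroxy-5,5,8a-trimethyldecahydronaphthalen-1-yl]pent-2-ynoate | COC(=O)C#CCC[C@H]1[C@]2(C)CC[C@@H](O)C(C)(C)[C@H]2CC[C@]1(O)C1SCCCS1 | intermediate
21 | alkenylcopper adduct of 20, copper on C14 cis to the new methyl (not isolated) | C/C(=C(\[Cu])C(=O)OC)CC[C@H]1[C@]2(C)CC[C@@H](O)C(C)(C)[C@H]2CC[C@]1(O)C1SCCCS1 | intermediate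
22 | methyl (2Z)-5-[(1S,2R,4aS,6R,8aR)-2-(1,3-dithian-2-yl)-2,6-dihydroxy-5,5,8a-trimethyldecahydronaphthalen-1-yl]-3-methylpent-2-enoate | C/C(=C/C(=O)OC)CC[C@H]1[C@]2(C)CC[C@@H](O)C(C)(C)[C@H]2CC[C@]1(O)C1SCCCS1 | intermediate
23 | (2Z)-5-[(1S,2R,4aS,6R,8aR)-2-(1,3-dithian-2-yl)-2,6-dihydroxy-5,5,8a-trimethyldecahydronaphthalen-1-yl]-3-methylpent-2-enoic acid | C/C(=C/C(=O)O)CC[C@H]1[C@]2(C)CC[C@@H](O)C(C)(C)[C@H]2CC[C@]1(O)C1SCCCS1 | intermediate
24 | (2Z)-5-[(1S,2R,4aS,6R,8aR)-2-formyl-2,6-dihydroxy-5,5,8a-trimethyldecahydronaphthalen-1-yl]-3-methylpent-2-enoic acid | C/C(=C/C(=O)O)CC[C@H]1[C@]2(C)CC[C@@H](O)C(C)(C)[C@H]2CC[C@]1(O)C=O | target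

**Step count and risks**

Total step count: 14. Longest linear sequence: 14 steps (hex-5-ynoic acid 1 to target 24; geraniol 4 enters at step 2).

Steps most likely to fail:

1. Step 10 (key step). What may go wrong: proton transfer to the C7 carbanion before it acylates, or enolisation of the ketone by the dithiane anion in the one-flask sequence, so that ring closure or the C17 addition stays incomplete. Fallback, setting out from 14 and coming back at 17: the polarity of the ring closure is inverted. The primary hydroxyl of 14 is tosylated selectively (TsCl, pyridine, 0 °C) to give tosylate F1. Reduction of the ester with i-Bu2AlH at −78 °C gives aldehyde F2. Propane-1,3-dithiol and BF3·OEt2 convert it into the C8 dithiane F3. n-BuLi (2.2 equiv, THF, −30 °C) lithiates C8, which closes ring B by 6-exo-tet alkylation at C7 to give spiro-dithioketal F4. Hydrolysis (MeI, CaCO3, aqueous MeCN) gives ketone 17, which is isolated and treated with 2-lithio-1,3-dithiane as in the second half of step 10 to reach 18.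

2. Step 6. What may go wrong: no turnover at the vinyl group on the quaternary carbon because of steric shutdown of the metathesis. Fallback, setting out from 10 and coming back at 12: the allylsilane is made by olefination. Ozonolysis of the vinyl group of 10 (O3, CH2Cl2, −78 °C; Me2S) gives aldehyde F5. Wittig reaction with the ylide from [2-(trimethylsilyl)ethyl]triphenylphosphonium iodide and n-BuLi gives (Z)-allylsilane F6. Cyclisation with BF3·OEt2 as in step 7 should give the same vinylcyclohexanol 12.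

3. Step 7. What may go wrong: poor facial selectivity at C5, or Lewis acid-induced rearrangement of the epoxide to a ketone before C–C bond formation. Fallback, setting out from 10 and coming back at 14: ring A is closed by a radical instead of a cation. Cross-metathesis of 10 with methyl acrylate (same ruthenium catalyst) gives enoate F7. Cp2TiCl (from Cp2TiCl2 and Zn, THF) opens the epoxide to the tertiary C4 radical, which adds 6-exo to the enoate and gives hydroxy diester F8 after protonation. LiBH4 reduces the unhindered C7 ester selectively and returns diol 14. This fallback relies on a metathesis at the same vinyl group as step 6, so it answers only a failure of the cationic ring closure.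

**Further compounds**

F1 | step 10 | C7 tosylate of diol 14 (3-OH free) | C[Si](C)(C)C#CCC[C@H](C(=O)OC)[C@]1(C)CC[C@@H](O)C(C)(C)[C@H]1CCOS(=O)(=O)c1ccc(C)cc1
F2 | step 10 | C8 aldehyde from F1 | C[Si](C)(C)C#CCC[C@H](C=O)[C@]1(C)CC[C@@H](O)C(C)(C)[C@H]1CCOS(=O)(=O)c1ccc(C)cc1
F3 | step 10 | C8 1,3-dithiane from F2 | C[Si](C)(C)C#CCC[C@H](C1SCCCS1)[C@]1(C)CC[C@@H](O)C(C)(C)[C@H]1CCOS(=O)(=O)c1ccc(C)cc1
F4 | step 10 | spiro-dithioketal of ketone 17 at C8 | C[Si](C)(C)C#CCC[C@H]1[C@]2(C)CC[C@@H](O)C(C)(C)[C@H]2CCC13SCCCS3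
F5 | step 6 | aldehyde from ozonolysis of the vinyl group of 10 | C[Si](C)(C)C#CCC[C@H](C(=O)OC)[C@](C=O)(C)CC[C@H]1OC1(C)C
F6 | step 6 | (Z)-allylsilane isomer of 11 | C[Si](C)(C)C#CCC[C@H](C(=O)OC)[C@](/C=C\C[Si](C)(C)C)(C)CC[C@H]1OC1(C)C
F7 | step 7 | (E)-enoate from 10 and methyl acrylate | C[Si](C)(C)C#CCC[C@H](C(=O)OC)[C@](/C=C/C(=O)OC)(C)CC[C@H]1OC1(C)C
F8 | step 7 | ring A hydroxy diester with a CH2CO2Me group on C5 | C[Si](C)(C)C#CCC[C@H](C(=O)OC)[C@]1(C)CC[C@@H](O)C(C)(C)[C@H]1CC(=O)OC
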